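**Plan**

- Retrosynthetic cuts, in order: the two O–CH2Ph bonds; the C1–C6 bond of ring C (its C2 and C4 hydroxyls traced back to ketones); the acyl C–O bond to O4 of ring B; the A–B depside C(=O)–O bond; the C–C bonds of the triketide chain.
- Enabling feature: ring C is a 2,4-dihydroxy-3,5,6-trimethylbenzoyl group. Its ester carbonyl, ring atoms C1–C6 and the C6 methyl are C1, C2–C7 and C8 of a 4,6-dimethyl-3,5,7-trioxooctanoyl chain. The ester to O4 of ring B, which lies between the C3 and C5 methyls, can therefore be made from a small acylketene before the hexasubstituted ring exists.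
- Forward: rings A and B both come from atraric acid (ring A by turning the ester carbon into a methyl group, ring B by adding the C5 methyl). They are joined as the depside and O4–H of ring B is set free.
- A dioxinone is extended by one methylation and two Claisen acylations to a diketo-dioxinone. Thermolysis acylates the A–B phenol, mild base folds the chain into ring C (the last ring formed), and hydrogenolysis ends the route.
- Stereochemistry: the target has no stereocentre. The methine and carbinol centres of the chain intermediates are labile mixtures that vanish on aromatisation, so nothing has to be controlled.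

Key step: step 15

Remark: enolates, phenoxides and other salts made by deprotonating a numbered compound are treated as ionised forms of that compound and carry no number of their own.
Remark: the keto-dioxinones, the acylketene, the triketo ester and its aldol adduct are mixtures of epimers and keto–enol forms; they are drawn as keto forms without stereodescriptors.

**Route**

Step 1
Reactants: 1 atraric acid (methyl 2,4-dihydroxy-3,6-dimethylbenzoate)
Product: 2 methyl 4-(benzyloxy)-2-hydroxy-3,6-dimethylbenzoate
Conditions: BnBr (1.05 equiv), K2CO3, acetone, reflux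
Reagents that add atoms: benzyl bromide, BrCc1ccccc1
Why: Williamson etherification in which the C2 hydroxyl, held in a hydrogen bond to the ester carbonyl, stays untouched while the more acidic, free C4 phenol is alkylated.

Step 2
Reactants: 2 methyl 4-(benzyloxy)-2-hydroxy-3,6-dimethylbenzoate
Product: 3 3-(benzyloxy)-6-(hydroxymethyl)-2,5-dimethylphenol
Conditions: LiAlH4, THF, 0 °C to reflux; aqueous work-up
Reagents that add atoms: none
Why: Hydride reduction of the salicylate ester to the benzylic alcohol with LiAlH4, which leaves the aryl benzyl ether alone, and any further reduction to the cresol would only anticipate step 3.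

Step 3
Reactants: 3 3-(benzyloxy)-6-(hydroxymethyl)-2,5-dimethylphenol
Product: 4 3-(benzyloxy)-2,5,6-trimethylphenol
Conditions: Et3SiH (3 equiv), CF3CO2H, CH2Cl2, 0 °C
Reagents that add atoms: none
Why: Ionic hydrogenation, in which acid ionises the ortho-hydroxybenzyl alcohol to an ortho-quinone methide or benzylic cation that Et3SiH reduces to the third ring A methyl, leaving the phenol between two methyls free.

Step 4
Reactants: 1 atraric acid
Product: 5 methyl 5-formyl-2,4-dihydroxy-3,6-dimethylbenzoate
Conditions: Cl2CHOMe, TiCl4, CH2Cl2, −10 °C to rt; aqueous HCl work-up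
Reagents that add atoms: dichloromethyl methyl ether, COC(Cl)Cl; water, O
Why: Rieche formylation, in which TiCl4 bound to the phenolic oxygens delivers the electrophile to C5, the only unsubstituted ring carbon, ortho to the C4 hydroxyl.

Step 5
Reactants: 5 methyl 5-formyl-2,4-dihydroxy-3,6-dimethylbenzoate
Product: 6 methyl 2,4-dihydroxy-3,5,6-trimethylbenzoate
Conditions: Et3SiH (3 equiv), CF3CO2H, rt
Reagents that add atoms: none
Why: Ionic hydrogenation of a hydroxybenzaldehyde, whose protonated form is a benzylic cation stabilised by the ortho and para hydroxyls and is reduced twice by Et3SiH to the methyl group without touching the ester.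

Step 6
Reactants: 6 methyl 2,4-dihydroxy-3,5,6-trimethylbenzoate
Product: 7 methyl 2-hydroxy-4-(methoxymethoxy)-3,5,6-trimethylbenzoate
Conditions: MOMCl (1.1 equiv), iPr2NEt, CH2Cl2, 0 °C to rt
Reagents that add atoms: chloromethyl methyl ether, COCCl
Why: Chemoselective O-alkylation (acetal ether formation) of the C4 hydroxyl, which is para to the ester and not hydrogen-bonded, while the chelated C2 hydroxyl does not react under amine base.

Step 7
Reactants: 7 methyl 2-hydroxy-4-(methoxymethoxy)-3,5,6-trimethylbenzoate
Product: 8 methyl 2-(benzyloxy)-4-(methoxymethoxy)-3,5,6-trimethylbenzoate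
Conditions: BnBr, K2CO3, DMF, 70 °C
Reagents that add atoms: benzyl bromide, BrCc1ccccc1
Why: Williamson etherification under more forcing conditions, which breaks the chelate and benzylates the remaining C2 phenol.

Step 8
Reactants: 8 methyl 2-(benzyloxy)-4-(methoxymethoxy)-3,5,6-trimethylbenzoate
Product: 9 2-(benzyloxy)-4-(methoxymethoxy)-3,5,6-trimethylbenzoic acid
Conditions: KOH, DMSO–H2O, 90 °C; then aqueous KHSO4 to pH 4, 0 °C
Reagents that add atoms: potassium hydroxide, [K+].[OH-]
Why: Saponification of a di-ortho-substituted methyl benzoate by poorly solvated hydroxide in hot aqueous DMSO, to which both ethers are stable, followed by a mild acidification that keeps the MOM acetal.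

Step 9
Reactants: 9 2-(benzyloxy)-4-(methoxymethoxy)-3,5,6-trimethylbenzoic acid; 4 3-(benzyloxy)-2,5,6-trimethylphenol
Product: 11 3-(benzyloxy)-2,5,6-trimethylphenyl 2-(benzyloxy)-4-(methoxymethoxy)-3,5,6-trimethylbenzoate, via acid chloride 10 (not isolated)
Conditions: 1-chloro-N,N,2-trimethylprop-1-en-1-amine, CH2Cl2, 0 °C to rt; then 4, NaH, THF, 0 °C to rt
Reagents that add atoms: none
Why: Depside esterification through an acid chloride made under neutral conditions (α-chloroenamine, no free HCl, so the MOM acetal survives) and acylation of the sodium phenoxide, the standard way to join a 2,6-disubstituted benzoyl unit to a 2,6-disubstituted phenol.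

Step 10
Reactants: 11 3-(benzyloxy)-2,5,6-trimethylphenyl 2-(benzyloxy)-4-(methoxymethoxy)-3,5,6-trimethylbenzoate
Product: 12 3-(benzyloxy)-2,5,6-trimethylphenyl 2-(benzyloxy)-4-hydroxy-3,5,6-trimethylbenzoate
Conditions: HCl (1.25 M in MeOH), THF, rt
Reagents that add atoms: none
Why: Acid-catalysed acetal exchange removes the aryl MOM ether as dimethoxymethane, which methanol keeps from alkylating the free C–H of ring A, while benzyl ethers and the hindered aryl ester are stable to methanolic HCl at room temperature.

Step 11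
Reactants: 13 2,2,6-trimethyl-4H-1,3-dioxin-4-one
Product: 14 6-ethyl-2,2-dimethyl-4H-1,3-dioxin-4-one
Conditions: LiN(iPr)2, THF, −78 °C; MeI, DMPU, −78 to −40 °C
Reagents that add atoms: iodomethane, CI
Why: γ-Alkylation of the lithium dienolate of the dioxinone, with the polar cosolvent steering methylation to the terminal carbon.

Step 12
Reactants: 14 6-ethyl-2,2-dimethyl-4H-1,3-dioxin-4-one
Product: 15 2,2-dimethyl-6-(3-oxopentan-2-yl)-4H-1,3-dioxin-4-one (racemic)
Conditions: LiN(SiMe3)2 (2 equiv), 14 (2 equiv), THF, −78 °C; EtCOCl (1 equiv); aqueous NH4Cl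
Reagents that add atoms: propanoyl chloride, CCC(Cl)=O
Why: Crossed Claisen condensation (γ-acylation of the dienolate by an acid chloride), in which the second equivalent of dienolate takes up the proton of the more acidic β-keto product.

Step 13
Reactants: 15 2,2-dimethyl-6-(3-oxopentan-2-yl)-4H-1,3-dioxin-4-one
Product: 16 2,2-dimethyl-6-(4-methyl-3,5-dioxohexan-2-yl)-4H-1,3-dioxin-4-one (mixture of epimers and enol forms)
Conditions: LiN(iPr)2 (2.5 equiv), THF, −78 °C; MeC(O)N(OMe)Me, −78 to −40 °C; aqueous NH4Cl
Reagents that add atoms: N-methoxy-N-methylacetamide, CC(=O)N(C)OC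
Why: Dianion acylation, in which the second deprotonation takes place at the CH2 of the ethyl ketone and this more reactive terminal enolate attacks the N-methoxy-N-methylamide, whose chelated tetrahedral adduct prevents over-addition and gives the 1,3-diketone on quench.

Step 14
Reactants: 12 3-(benzyloxy)-2,5,6-trimethylphenyl 2-(benzyloxy)-4-hydroxy-3,5,6-trimethylbenzoate; 16 2,2-dimethyl-6-(4-methyl-3,5-dioxohexan-2-yl)-4H-1,3-dioxin-4-one
Product: 18 3-(benzyloxy)-2,5,6-trimethylphenyl 2-(benzyloxy)-4-[(4,6-dimethyl-3,5,7-trioxooctanoyl)oxy]-3,5,6-trimethylbenzoate, via acylketene 17 (not isolated)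
Conditions: 16 (1.5–2 equiv, added in portions), toluene, 110 °C, sealed tube; concentrate and use crude
Reagents that add atoms: none
Why: Retro-hetero-Diels–Alder loss of acetone from the dioxinone releases acylketene 17, which the phenolic O–H of 12 should capture at the sterically open ketene carbon in a hydrogen-bond-assisted addition that tolerates the two ortho methyl groups.

Step 15
Reactants: 18 3-(benzyloxy)-2,5,6-trimethylphenyl 2-(benzyloxy)-4-[(4,6-dimethyl-3,5,7-trioxooctanoyl)oxy]-3,5,6-trimethylbenzoate
Product: 20 3-(benzyloxy)-2,5,6-trimethylphenyl 2-(benzyloxy)-4-[(2,4-dihydroxy-3,5,6-trimethylbenzoyl)oxy]-3,5,6-trimethylbenzoate, via cyclic aldol adduct 19 (not isolated)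
Conditions: Et3N, CH2Cl2, 0 °C to rt; then HCl (4 M in 1,4-dioxane), rt
Reagents that add atoms: none
Why: Et3N reversibly enolises the C2 methylene of the chain, the only CH2 between two carbonyls and its most acidic and least hindered carbon acid, and this enolate adds to the C7 methyl ketone to form the C2–C7 bond (C1–C6 of ring C) as tertiary aldol 19; acid then removes water across C2–C7 and the C3 and C5 ketones enolise through C4–H and C6–H to the benzene ring with both hydroxyls free. The closest known reaction is the biomimetic aldol aromatisation of 3,5,7-triketo esters set free from diketo-dioxinones, which gives resorcylates. Ring C closes in a 6-exo-trig aldol mode with the enolate double bond inside the forming ring. No stereocentre remains in the product, since the centres at C2, C4, C6 and C7 of 19 are all erased on aromatisation. The step needs aldol closure to outrun acyl transfer at the aryl ester, that is loss of the A–B aryloxide by elimination to the acylketene, lactonisation of the C5 enol oxygen to a 4-hydroxy-2-pyranone, or Claisen closure of C6 onto C1. This should be secured by the weak amine base in an aprotic, non-nucleophilic solvent at or below room temperature, by the C6 methyl group, which makes the Claisen nucleophile a hindered tertiary carbon and its product a quaternary triketone that cannot aromatise, and by the irreversible aromatisation that follows 19.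

Step 16
Reactants: 20 3-(benzyloxy)-2,5,6-trimethylphenyl 2-(benzyloxy)-4-[(2,4-dihydroxy-3,5,6-trimethylbenzoyl)oxy]-3,5,6-trimethylbenzoate
Product: 21 thielavin Z8 (3-hydroxy-2,5,6-trimethylphenyl 4-[(2,4-dihydroxy-3,5,6-trimethylbenzoyl)oxy]-2-hydroxy-3,5,6-trimethylbenzoate)
Conditions: H2 (1 atm), 10% Pd/C, EtOAc, rt
Reagents that add atoms: none
Why: Catalytic hydrogenolysis cleaves both aryl benzyl ethers, while the two depside esters and the phenols are inert to H2 under neutral conditions.

**Compound list**

1 | atraric acid (methyl 2,4-dihydroxy-3,6-dimethylbenzoate) | COC(=O)c1c(C)cc(O)c(C)c1O | starting material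
2 | methyl 4-(benzyloxy)-2-hydroxy-3,6-dimethylbenzoate | COC(=O)c1c(C)cc(OCc2ccccc2)c(C)c1O | intermediate
3 | 3-(benzyloxy)-6-(hydroxymethyl)-2,5-dimethylphenol | OCc1c(C)cc(OCc2ccccc2)c(C)c1O | intermediate
4 | 3-(benzyloxy)-2,5,6-trimethylphenol (ring A) | Cc1cc(OCc2ccccc2)c(C)c(O)c1C | intermediate
5 | methyl 5-formyl-2,4-dihydroxy-3,6-dimethylbenzoate | COC(=O)c1c(C)c(C=O)c(O)c(C)c1O | intermediate
6 | methyl 2,4-dihydroxy-3,5,6-trimethylbenzoate | COC(=O)c1c(C)c(C)c(O)c(C)c1O | intermediate
7 | methyl 2-hydroxy-4-(methoxymethoxy)-3,5,6-trimethylbenzoate | COCOc1c(C)c(C)c(C(=O)OC)c(O)c1C | intermediate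
8 | methyl 2-(benzyloxy)-4-(methoxymethoxy)-3,5,6-trimethylbenzoate | COCOc1c(C)c(C)c(C(=O)OC)c(OCc2ccccc2)c1C | intermediate
9 | 2-(benzyloxy)-4-(methoxymethoxy)-3,5,6-trimethylbenzoic acid (ring B) | COCOc1c(C)c(C)c(C(=O)O)c(OCc2ccccc2)c1C | intermediate
10 | 2-(benzyloxy)-4-(methoxymethoxy)-3,5,6-trimethylbenzoyl chloride | COCOc1c(C)c(C)c(C(=O)Cl)c(OCc2ccccc2)c1C | intermediate
11 | 3-(benzyloxy)-2,5,6-trimethylphenyl 2-(benzyloxy)-4-(methoxymethoxy)-3,5,6-trimethylbenzoate | COCOc1c(C)c(C)c(C(=O)Oc2c(C)c(OCc3ccccc3)cc(C)c2C)c(OCc4ccccc4)c1C | intermediate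
12 | 3-(benzyloxy)-2,5,6-trimethylphenyl 2-(benzyloxy)-4-hydroxy-3,5,6-trimethylbenzoate (A–B phenol) | Oc1c(C)c(C)c(C(=O)Oc2c(C)c(OCc3ccccc3)cc(C)c2C)c(OCc4ccccc4)c1C | intermediate
13 | 2,2,6-trimethyl-4H-1,3-dioxin-4-one | CC1=CC(=O)OC(C)(C)O1 | starting material
14 | 6-ethyl-2,2-dimethyl-4H-1,3-dioxin-4-one | CCC1=CC(=O)OC(C)(C)O1 | intermediate
15 | 2,2-dimethyl-6-(3-oxopentan-2-yl)-4H-1,3-dioxin-4-one (racemic) | CCC(=O)C(C)C1=CC(=O)OC(C)(C)O1 | intermediate
16 | 2,2-dimethyl-6-(4-methyl-3,5-dioxohexan-2-yl)-4H-1,3-dioxin-4-one (epimer mixture) | CC(=O)C(C)C(=O)C(C)C1=CC(=O)OC(C)(C)O1 | intermediate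
17 | 4,6-dimethyl-3,5,7-trioxooct-1-en-1-one (acylketene, epimer mixture) | CC(=O)C(C)C(=O)C(C)C(=O)C=C=O | intermediate
18 | 3-(benzyloxy)-2,5,6-trimethylphenyl 2-(benzyloxy)-4-[(4,6-dimethyl-3,5,7-trioxooctanoyl)oxy]-3,5,6-trimethylbenzoate (epimer and enol mixture) | CC(=O)C(C)C(=O)C(C)C(=O)CC(=O)Oc1c(C)c(C)c(C(=O)Oc2c(C)c(OCc3ccccc3)cc(C)c2C)c(OCc4ccccc4)c1C | intermediate
19 | 3-(benzyloxy)-2,5,6-trimethylphenyl 2-(benzyloxy)-4-[(2-hydroxy-2,3,5-trimethyl-4,6-dioxocyclohexane-1-carbonyl)oxy]-3,5,6-trimethylbenzoate (diastereomer mixture) | CC5(O)C(C)C(=O)C(C)C(=O)C5C(=O)Oc1c(C)c(C)c(C(=O)Oc2c(C)c(OCc3ccccc3)cc(C)c2C)c(OCc4ccccc4)c1C | intermediate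
20 | 3-(benzyloxy)-2,5,6-trimethylphenyl 2-(benzyloxy)-4-[(2,4-dihydroxy-3,5,6-trimethylbenzoyl)oxy]-3,5,6-trimethylbenzoate | Cc1c(C)c(O)c(C)c(O)c1C(=O)Oc5c(C)c(C)c(C(=O)Oc2c(C)c(OCc3ccccc3)cc(C)c2C)c(OCc4ccccc4)c5C | intermediate
21 | thielavin Z8 (no stereocentre) | Cc1cc(O)c(C)c(OC(=O)c2c(C)c(C)c(OC(=O)c3c(C)c(C)c(O)c(C)c3O)c(C)c2O)c1C | target

**Step count**

Total step count: 16.
Longest linear sequence: 10 steps (1 → 5 → 6 → 7 → 8 → 9 → 11 → 12 → 18 → 20 → 21, that is steps 4–10 and 14–16).

**Steps most likely to fail**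

Step 14. The di-ortho-methylated phenol of 12 may capture the acylketene more slowly than the ketene lactonises onto its own C5 enol oxygen (giving a 4-hydroxy-2-pyranone) or dimerises. The fallback sets out from 16 and comes back at 18. Thermolysis of 16 in toluene at 110 °C (sealed tube) with an excess of 2-methylpropane-2-thiol, a small and strongly nucleophilic trap, should give S-tert-butyl 4,6-dimethyl-3,5,7-trioxooctanethioate F1. Treating F1 (in excess) with 12 and silver trifluoroacetate AgOCOCF3 in THF at room temperature should then transfer the acyl group to the phenol by the thiophile-promoted alcoholysis known for β-keto thioesters, giving 18 in concentrated solution and without heating.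

Step 15. The enolate of the aryl β-keto ester may expel the A–B aryloxide (elimination to the acylketene, or lactonisation to a pyranone) faster than it closes onto the C7 ketone. The fallback sets out from 6 and 12 and comes back at 21; it makes ring C beforehand and joins it by conventional depside esterification. Exhaustive benzylation of 6 (BnBr, K2CO3, DMF, 80 °C) should give methyl 2,4-bis(benzyloxy)-3,5,6-trimethylbenzoate F2. Hydrolysis (KOH, DMSO–H2O, 90 °C) should give 2,4-bis(benzyloxy)-3,5,6-trimethylbenzoic acid F3. Oxalyl chloride with catalytic DMF in CH2Cl2 should give 2,4-bis(benzyloxy)-3,5,6-trimethylbenzoyl chloride F4. Acylation of the sodium salt of 12 (NaH, THF) should give tetra-O-benzyl thielavin Z8 F5, and hydrogenolysis (H2, Pd/C, EtOAc) of all four benzyl ethers should give 21.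

Step 13. The second deprotonation of 15 may be incomplete, or the dianion may be acylated on oxygen or at the methine next to the dioxinone instead of the terminal carbon. The fallback sets out from 14 and comes back at 16; it brings in the last four carbons with the distal ketone masked, starting from commercial ethyl 2-methylacetoacetate. Ketalisation (ethylene glycol, TsOH, toluene, reflux with removal of water) should give ethyl 2-(2-methyl-1,3-dioxolan-2-yl)propanoate F6. Aminolysis with MeNHOMe·HCl and iPrMgCl in THF at −20 °C should give N-methoxy-N-methyl-2-(2-methyl-1,3-dioxolan-2-yl)propanamide F7. The lithium dienolate of 14 (LiN(SiMe3)2, THF, −78 °C) should be acylated by F7 at its γ-carbon to give 2,2-dimethyl-6-[4-(2-methyl-1,3-dioxolan-2-yl)-3-oxopentan-2-yl]-4H-1,3-dioxin-4-one F8. Aqueous HCl in THF at room temperature should unmask the ketone to give 16.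

**Further compounds**

F1 | step 14 | S-tert-butyl 4,6-dimethyl-3,5,7-trioxooctanethioate | CC(=O)C(C)C(=O)C(C)C(=O)CC(=O)SC(C)(C)C
F2 | step 15 | methyl 2,4-bis(benzyloxy)-3,5,6-trimethylbenzoate | COC(=O)c1c(C)c(C)c(OCc2ccccc2)c(C)c1OCc3ccccc3
F3 | step 15 | 2,4-bis(benzyloxy)-3,5,6-trimethylbenzoic acid | OC(=O)c1c(C)c(C)c(OCc2ccccc2)c(C)c1OCc3ccccc3
F4 | step 15 | 2,4-bis(benzyloxy)-3,5,6-trimethylbenzoyl chloride | ClC(=O)c1c(C)c(C)c(OCc2ccccc2)c(C)c1OCc3ccccc3
F5 | step 15 | 3-(benzyloxy)-2,5,6-trimethylphenyl 2-(benzyloxy)-4-{[2,4-bis(benzyloxy)-3,5,6-trimethylbenzoyl]oxy}-3,5,6-trimethylbenzoate | Cc1c(C)c(OCc6ccccc6)c(C)c(OCc7ccccc7)c1C(=O)Oc5c(C)c(C)c(C(=O)Oc2c(C)c(OCc3ccccc3)cc(C)c2C)c(OCc4ccccc4)c5C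
F6 | step 13 | ethyl 2-(2-methyl-1,3-dioxolan-2-yl)propanoate | CCOC(=O)C(C)C1(C)OCCO1
F7 | step 13 | N-methoxy-N-methyl-2-(2-methyl-1,3-dioxolan-2-yl)propanamide | CON(C)C(=O)C(C)C1(C)OCCO1
F8 | step 13 | 2,2-dimethyl-6-[4-(2-methyl-1,3-dioxolan-2-yl)-3-oxopentan-2-yl]-4H-1,3-dioxin-4-one | CC(C(=O)C(C)C1(C)OCCO1)C2=CC(=O)OC(C)(C)O2
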